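**Plan**
- Retrosynthesis: cut the O6–vanilloyl ester bond, take the 8(14)-methylene-9-ol back to a C14 ester with a C9 enol silane, take H5/O6 back to a C5=C6 alkene, then cut C7–C8 and C1–C10 of the seven-membered ring together.
- Enabling feature: in the seven-membered ring C1–C10–C9–C8(C14)–C7–C6–C5, the piece C10–C9(O)–C8(C14) is a 2-siloxyvinyl diazoacetate and the piece C7–C6–C5–C1 is a 1-vinyl-2-methylcyclopentene whose ring alkene ends at the quaternary C1.
- Forward order: the five-membered ring comes from (S)-terpinen-4-ol (ozonolysis, aldol re-closure, methylenation); the seven-membered ring is then closed by rhodium carbenoid cyclopropanation and Cope shift; redox adjustment and vanilloylation finish.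
- Stereochemistry: C4 comes from terpinen-4-ol; C1 from the catalyst-set cyclopropane and the stereospecific boat Cope shift; C5 and C6 from syn hydroboration on the α face; C9 from a catalyst-controlled CBS reduction.

Key step: step 7

Remarks: (S)-terpinen-4-ol is assumed to be available in high enantiomeric purity. Locants follow the daucane skeleton: C1 is the quaternary ring-fusion carbon with methyl C15, C4 the isopropyl carbinol, C5 the ring-fusion CH, C6 the ester carbinol, C8 carries C14, C9 is the free carbinol. α is the face of H5 and β the face of C15.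

**Step 1**
Reactants: 1 (S)-terpinen-4-ol
Product: 2 (S)-terpinen-4-ol triethylsilyl ether
Conditions: TESOTf, 2,6-lutidine, CH2Cl2, −78 → 0 °C
Reagents that add atoms: triethylsilyl trifluoromethanesulfonate, CC[Si](CC)(CC)OS(=O)(=O)C(F)(F)F
Why: Silyl triflate silylation of a hindered tertiary alcohol; the ether prevents retro-aldol and hemiketal formation after ring cleavage, keeps the hydroxyl away from the carbenoid later, and leaves C4 untouched.

**Step 2**
Reactants: 2 (S)-terpinen-4-ol triethylsilyl ether
Product: 4 (3S)-6-oxo-3-(propan-2-yl)-3-(triethylsilyloxy)heptanal, via secondary ozonide 3 (not isolated)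
Conditions: O3, CH2Cl2, −78 °C; then PPh3, −78 °C → rt
Reagents that add atoms: ozone, [O-][O+]=O
Why: Ozonolysis (Criegee mechanism) of the only C=C bond followed by phosphine reduction of the ozonide opens the six-membered ring to the 1,6-keto aldehyde without affecting the silyl ether or C4.

**Step 3**
Reactants: 4 (3S)-6-oxo-3-(propan-2-yl)-3-(triethylsilyloxy)heptanal
Product: 5 (5R)-2-methyl-5-(propan-2-yl)-5-(triethylsilyloxy)cyclopent-1-ene-1-carbaldehyde
Conditions: piperidine, AcOH (0.3 equiv each), benzene, 60 °C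
Reagents that add atoms: none
Why: Amine-salt catalysed intramolecular aldol condensation in which the enamine of the aldehyde adds to the methyl ketone and water is lost, which should give the cyclopentenecarbaldehyde rather than the acetylcyclopentene favoured by hydroxide; C4 has no acidic hydrogen and cannot epimerise.

**Step 4**
Reactants: 5 (5R)-2-methyl-5-(propan-2-yl)-5-(triethylsilyloxy)cyclopent-1-ene-1-carbaldehyde
Product: 6 triethyl{[(1R)-2-ethenyl-3-methyl-1-(propan-2-yl)cyclopent-2-en-1-yl]oxy}silane
Conditions: Ph3PCH3Br, KOtBu, THF, 0 °C → rt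
Reagents that add atoms: methyltriphenylphosphonium bromide, C[P+](c1ccccc1)(c1ccccc1)c1ccccc1.[Br-]
Why: Wittig methylenation with the small unstabilised ylide should convert even this hindered enal into the vinyl group (C7); no stereocenter is formed.

**Step 5**
Reactants: 7 methyl acetoacetate
Product: 8 methyl 2-diazo-3-oxobutanoate
Conditions: p-ABSA, Et3N, MeCN, 0 °C → rt
Reagents that add atoms: 4-acetamidobenzenesulfonyl azide, CC(=O)Nc1ccc(cc1)S(=O)(=O)N=[N+]=[N-]
Why: Regitz diazo transfer to the doubly activated methylene group is a standard route to diazoacetoacetates.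

**Step 6**
Reactants: 8 methyl 2-diazo-3-oxobutanoate
Product: 9 methyl 3-(tert-butyldimethylsilyloxy)-2-diazobut-3-enoate
Conditions: TBSOTf, Et3N, CH2Cl2, 0 °C
Reagents that add atoms: tert-butyldimethylsilyl trifluoromethanesulfonate, CC(C)(C)[Si](C)(C)OS(=O)(=O)C(F)(F)F
Why: Soft enolisation and O-silylation of the methyl ketone give the 2-siloxyvinyl diazoacetate, with the diazo group intact under these non-acidic conditions.

**Step 7**
Reactants: 6 triethyl{[(1R)-2-ethenyl-3-methyl-1-(propan-2-yl)cyclopent-2-en-1-yl]oxy}silane; 9 methyl 3-(tert-butyldimethylsilyloxy)-2-diazobut-3-enoate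
Product: 11 methyl (1R,4R)-9-(tert-butyldimethylsilyloxy)-4-(triethylsilyloxy)dauca-5,8-dien-14-oate, via cis-divinylcyclopropane 10 (not isolated)
Conditions: 9 (1.5 equiv) added slowly to 6 and Rh2(S-PTAD)4 (1 mol %), hexanes, 0 °C → rt; then 60 °C
Reagents that add atoms: none
Why: Rh2(S-PTAD)4 expels N2 from 9 to give a donor–acceptor rhodium carbenoid that cyclopropanates the monosubstituted C6=C7 bond of 6 in a concerted [2+1] addition with the siloxyvinyl group cis to the cyclopentenyl group (closure of the three-membered ring C6–C7–C8), and the cis-divinylcyclopropane 10 then undergoes a Cope [3,3] shift that breaks C6–C8 and joins C10 to C1. The closest known reaction type is the dirhodium tetracarboxylate catalysed tandem cyclopropanation/Cope (formal 4+3) reaction of 2-siloxyvinyl diazoacetates with 1,3-dienes, which tolerates a fully substituted diene terminus. The seven-membered ring closes by this pericyclic ring expansion itself: the boat transition state holds both alkenyl arms over the cyclopropane, so C1–C10 formation and C6–C8 cleavage are one event and only cis ring alkenes can result. The single new stereocenter, quaternary C1, is fixed by the configuration of C6 in 10 (the (1R,2S) cyclopropane is the one expected from this catalyst enantiomer with a monosubstituted alkene) together with the fixed ring-alkene geometry in which C15 is cis to C6, so that C10 arrives on the α face and C15 ends up β. The step needs selectivity for the vinyl group over the tetrasubstituted ring alkene and for the carbenoid carbon over its vinylogous terminus, which the steric demand of the carbenoid, the bulky carboxylate ligands and the hydrocarbon solvent should secure, and it needs the cis-divinyl (E-selective) cyclopropanation typical of donor–acceptor carbenoids. The C4 stereocenter is remote from the reacting vinyl group, so the catalyst rather than the substrate should decide the face.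

**Step 8**
Reactants: 11 methyl (1R,4R)-9-(tert-butyldimethylsilyloxy)-4-(triethylsilyloxy)dauca-5,8-dien-14-oate
Product: 13 methyl (1R,4R,5S,6S)-9-(tert-butyldimethylsilyloxy)-6-hydroxy-4-(triethylsilyloxy)dauc-8-en-14-oate, via C6 monoalkylborane 12 (not isolated)
Conditions: BH3·THF, THF, 0 °C → rt; then NaBO3·4H2O, H2O, rt
Reagents that add atoms: sodium perborate tetrahydrate, [Na+].[Na+].O[B-]1(O)OO[B-](O)(O)OO1
Why: Hydroboration–oxidation places boron on the less substituted C6 and hydrogen on C5 in a syn addition, expected on the α face anti to the angular methyl C15 and the pseudoaxial C4 silyloxy group (as with angular-methyl ring-fusion alkenes), which sets H5α and O6α together; the push–pull tetrasubstituted C8=C9 bond is inert and the mild perborate oxidation proceeds with retention and should spare the enol silane.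

**Step 9**
Reactants: 13 methyl (1R,4R,5S,6S)-9-(tert-butyldimethylsilyloxy)-6-hydroxy-4-(triethylsilyloxy)dauc-8-en-14-oate
Product: 15 (1R,4R,5S,6S)-6-hydroxy-4-(triethylsilyloxy)dauc-8(14)-en-9-one, via allylic diol 14 (not isolated)
Conditions: i-Bu2AlH (4 equiv), CH2Cl2, −78 °C; then 1 M HCl, THF, 0 °C
Reagents that add atoms: none
Why: Hydride 1,2-reduction of the β-siloxy enoate gives the C14 allylic alcohol, and brief dilute acid ionises the C14–O bond with the push of the enol silane and removes the silyl group (the 1,3-carbonyl transposition logic of the Stork–Danheiser sequence) to give the α-methylene ketone; the hindered tertiary silyl ether should survive, no stereocenter is touched, and a free C4 hydroxyl would in any case be tolerated in the remaining steps.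

**Step 10**
Reactants: 16 vanillic acid
Product: 18 4-(tert-butyldimethylsilyloxy)-3-methoxybenzoic acid, via silyl ester 17 (not isolated)
Conditions: TBSCl (2.5 equiv), imidazole, DMF, rt; then AcOH/THF/H2O, rt
Reagents that add atoms: tert-butyldimethylsilyl chloride, CC(C)(C)[Si](C)(C)Cl
Why: Exhaustive silylation followed by selective hydrolysis of the far more labile silyl ester leaves the aryl silyl ether, masking the phenol for the acylation.

**Step 11**
Reactants: 15 (1R,4R,5S,6S)-6-hydroxy-4-(triethylsilyloxy)dauc-8(14)-en-9-one; 18 4-(tert-butyldimethylsilyloxy)-3-methoxybenzoic acid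
Product: 20 (1R,4R,5S,6S)-9-oxo-4-(triethylsilyloxy)dauc-8(14)-en-6-yl 4-(tert-butyldimethylsilyloxy)-3-methoxybenzoate, via mixed anhydride 19 (not isolated)
Conditions: 18, 2,4,6-Cl3C6H2COCl, Et3N, THF, rt; then 15, DMAP, toluene, rt
Reagents that add atoms: none
Why: Yamaguchi esterification, in which DMAP attacks the unhindered aroyl carbonyl of the mixed anhydride and transfers it to the equatorial 6α-hydroxyl with retention at C6; C9 is still a ketone, so O6 is the only acylable oxygen and the tertiary silyl ether is inert.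

**Step 12**
Reactants: 20 (1R,4R,5S,6S)-9-oxo-4-(triethylsilyloxy)dauc-8(14)-en-6-yl 4-(tert-butyldimethylsilyloxy)-3-methoxybenzoate
Product: 21 (1R,4R,5S,6S,9S)-9-hydroxy-4-(triethylsilyloxy)dauc-8(14)-en-6-yl 4-(tert-butyldimethylsilyloxy)-3-methoxybenzoate
Conditions: (R)-2-methyl-CBS-oxazaborolidine (0.5 equiv), catecholborane, toluene, −78 °C
Reagents that add atoms: none
Why: Corey–Bakshi–Shibata reduction, in which the oxazaborolidine binds the ketone anti to the branched alkenyl carbon C8 (large group) and delivers hydride to the β face of C9 to give the 9S (9α) allylic alcohol under catalyst control; at −78 °C catecholborane reduces neither the aryl ester nor the 1,1-disubstituted alkene.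

**Step 13**
Reactants: 21 (1R,4R,5S,6S,9S)-9-hydroxy-4-(triethylsilyloxy)dauc-8(14)-en-6-yl 4-(tert-butyldimethylsilyloxy)-3-methoxybenzoate
Product: 22 (1R,4R,5S,6S,9S)-4,9-dihydroxydauc-8(14)-en-6-yl 4-hydroxy-3-methoxybenzoate (CNP0330487.1)
Conditions: Bu4NF, AcOH, THF, 0 °C → rt
Reagents that add atoms: none
Why: Fluoride cleaves the aryl and the tertiary silyl ether in one operation, and the acetic acid buffer should prevent acyl migration or ester cleavage; no stereocenter is affected.

**Compound list**
1 | (S)-terpinen-4-ol, (1S)-4-methyl-1-(propan-2-yl)cyclohex-3-en-1-ol | C1C=C(C)CC[C@@]1(O)C(C)C | starting material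
2 | triethyl{[(1S)-4-methyl-1-(propan-2-yl)cyclohex-3-en-1-yl]oxy}silane | C1C=C(C)CC[C@@]1(O[Si](CC)(CC)CC)C(C)C | intermediate
3 | secondary ozonide of 2 (1,2,4-trioxolane bridging the former alkene carbons; both bridgehead diastereomers) | CC12CC[C@@](O[Si](CC)(CC)CC)(C(C)C)CC(OO1)O2 | intermediate
4 | (3S)-6-oxo-3-(propan-2-yl)-3-(triethylsilyloxy)heptanal | O=CC[C@](O[Si](CC)(CC)CC)(C(C)C)CCC(C)=O | intermediate
5 | (5R)-2-methyl-5-(propan-2-yl)-5-(triethylsilyloxy)cyclopent-1-ene-1-carbaldehyde | O=CC1=C(C)CC[C@@]1(O[Si](CC)(CC)CC)C(C)C | intermediate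
6 | triethyl{[(1R)-2-ethenyl-3-methyl-1-(propan-2-yl)cyclopent-2-en-1-yl]oxy}silane | C=CC1=C(C)CC[C@@]1(O[Si](CC)(CC)CC)C(C)C | intermediate
7 | methyl acetoacetate | CC(=O)CC(=O)OC | starting material
8 | methyl 2-diazo-3-oxobutanoate | CC(=O)C(=[N+]=[N-])C(=O)OC | intermediate
9 | methyl 3-(tert-butyldimethylsilyloxy)-2-diazobut-3-enoate | C=C(O[Si](C)(C)C(C)(C)C)C(=[N+]=[N-])C(=O)OC | intermediate
10 | methyl (1R,2S)-1-[1-(tert-butyldimethylsilyloxy)ethenyl]-2-[(5R)-2-methyl-5-(propan-2-yl)-5-(triethylsilyloxy)cyclopent-1-en-1-yl]cyclopropane-1-carboxylate (cis-divinylcyclopropane) | COC(=O)[C@]1(C(=C)O[Si](C)(C)C(C)(C)C)C[C@H]1C1=C(C)CC[C@@]1(O[Si](CC)(CC)CC)C(C)C | intermediate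
11 | methyl (1R,4R)-9-(tert-butyldimethylsilyloxy)-4-(triethylsilyloxy)dauca-5,8-dien-14-oate | COC(=O)C1=C(O[Si](C)(C)C(C)(C)C)C[C@@]2(C)CC[C@@](O[Si](CC)(CC)CC)(C(C)C)C2=CC1 | intermediate
12 | 6α-borane of 11 (monoalkylborane, H5α) | COC(=O)C1=C(O[Si](C)(C)C(C)(C)C)C[C@@]2(C)CC[C@@](O[Si](CC)(CC)CC)(C(C)C)[C@@H]2[C@@H](B)C1 | intermediate
13 | methyl (1R,4R,5S,6S)-9-(tert-butyldimethylsilyloxy)-6-hydroxy-4-(triethylsilyloxy)dauc-8-en-14-oate | COC(=O)C1=C(O[Si](C)(C)C(C)(C)C)C[C@@]2(C)CC[C@@](O[Si](CC)(CC)CC)(C(C)C)[C@@H]2[C@@H](O)C1 | intermediate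
14 | (1R,4R,5S,6S)-9-(tert-butyldimethylsilyloxy)-4-(triethylsilyloxy)dauc-8-ene-6,14-diol | OCC1=C(O[Si](C)(C)C(C)(C)C)C[C@@]2(C)CC[C@@](O[Si](CC)(CC)CC)(C(C)C)[C@@H]2[C@@H](O)C1 | intermediate
15 | (1R,4R,5S,6S)-6-hydroxy-4-(triethylsilyloxy)dauc-8(14)-en-9-one | C=C1C[C@H](O)[C@@H]2[C@](C)(CC[C@@]2(O[Si](CC)(CC)CC)C(C)C)CC1=O | intermediate
16 | vanillic acid | COc1cc(C(=O)O)ccc1O | starting material
17 | tert-butyldimethylsilyl 4-(tert-butyldimethylsilyloxy)-3-methoxybenzoate | COc1cc(C(=O)O[Si](C)(C)C(C)(C)C)ccc1O[Si](C)(C)C(C)(C)C | intermediate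
18 | 4-(tert-butyldimethylsilyloxy)-3-methoxybenzoic acid | COc1cc(C(=O)O)ccc1O[Si](C)(C)C(C)(C)C | intermediate
19 | 4-(tert-butyldimethylsilyloxy)-3-methoxybenzoic 2,4,6-trichlorobenzoic anhydride | COc1cc(C(=O)OC(=O)c2c(Cl)cc(Cl)cc2Cl)ccc1O[Si](C)(C)C(C)(C)C | intermediate
20 | (1R,4R,5S,6S)-9-oxo-4-(triethylsilyloxy)dauc-8(14)-en-6-yl 4-(tert-butyldimethylsilyloxy)-3-methoxybenzoate | C=C1C[C@H](OC(=O)c2ccc(O[Si](C)(C)C(C)(C)C)c(OC)c2)[C@@H]2[C@](C)(CC[C@@]2(O[Si](CC)(CC)CC)C(C)C)CC1=O | intermediate
21 | (1R,4R,5S,6S,9S)-9-hydroxy-4-(triethylsilyloxy)dauc-8(14)-en-6-yl 4-(tert-butyldimethylsilyloxy)-3-methoxybenzoate | C=C1C[C@H](OC(=O)c2ccc(O[Si](C)(C)C(C)(C)C)c(OC)c2)[C@@H]2[C@](C)(CC[C@@]2(O[Si](CC)(CC)CC)C(C)C)C[C@@H]1O | intermediate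
22 | (1R,4R,5S,6S,9S)-4,9-dihydroxydauc-8(14)-en-6-yl 4-hydroxy-3-methoxybenzoate | C=C1C[C@H](OC(=O)c2ccc(O)c(OC)c2)[C@@H]2[C@](C)(CC[C@@]2(O)C(C)C)C[C@@H]1O | target

**Step count and risks**
Total: 13 steps. Longest linear sequence: 10 steps (steps 1–4, 7–9, 11–13) from (S)-terpinen-4-ol.

Step 7. The vinyl group of 6 lies between a fully substituted carbinol carbon and the ring alkene and may trap the bulky donor–acceptor carbenoid slowly, so that carbenoid dimerisation, allylic C–H insertion or reaction through the vinylogous terminus compete. The boat transition state must also carry C15 over the cyclopropane, which may slow the [3,3] shift. Fallback, setting out from 6 and 8: the smaller and more electrophilic acceptor–acceptor carbenoid from 8 (Rh2(esp)2, CH2Cl2) cyclopropanates the vinyl group to give the methyl 1-acetyl-2-cyclopentenylcyclopropane-1-carboxylate F1. Enol silylation (TBSOTf, Et3N) then gives the siloxyvinylcyclopropanes as a mixture of 10 and its trans-divinyl isomer F2. Heating in toluene (110–140 °C) rearranges the cis isomer and equilibrates the trans isomer through reversible homolysis of the doubly activated C6–C8 bond, returning to the route at 11. In this variant C1 rests on the C4 stereocenter alone, and a C1 epimer would have to be removed by chromatography.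

Step 8. The borane may add to the β face instead, because the isopropyl group at C4 and the folded seven-membered ring both lie on the α side; this would give the cis-fused 5β-H, 6β-hydroxy series. Fallback, setting out from 11 and replacing facial control by thermodynamic control: the β-face hydroboration product, the 5β-H,6β-alcohol F3, is oxidised with Dess–Martin periodinane to the cis-fused 6-ketone F4. DBU in toluene equilibrates C5 to the trans-fused 6-ketone F5, in which C6 is no longer cis to the isopropyl group. Reduction under thermodynamic control (SmI2, i-PrOH, THF) should give the equatorial 6α-alcohol, returning to the route at 13.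

Step 12. Hydride delivery to the β face of C9 has to pass the axial C15 methyl (1,3-relationship), so the catalyst may fail to override the substrate bias and the 9β-alcohol may predominate. Fallback, setting out from 20 and using substrate control plus inversion: Luche reduction (NaBH4, CeCl3·7H2O, MeOH, −78 °C) gives the 9β-alcohol F6 by attack on the open α face. Mitsunobu inversion with chloroacetic acid (PPh3, DIAD, toluene, 0 °C) gives the 9α-chloroacetate F7. Thiourea with NaHCO3 in EtOH removes the chloroacetate selectively beside the vanillate, returning to the route at 21.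

**Further compounds**
F1 | step 7 | methyl 1-acetyl-2-[(5R)-2-methyl-5-(propan-2-yl)-5-(triethylsilyloxy)cyclopent-1-en-1-yl]cyclopropane-1-carboxylate (mixture of cyclopropane stereoisomers) | COC(=O)C1(C(C)=O)CC1C1=C(C)CC[C@@]1(O[Si](CC)(CC)CC)C(C)C
F2 | step 7 | methyl (1S,2S)-1-[1-(tert-butyldimethylsilyloxy)ethenyl]-2-[(5R)-2-methyl-5-(propan-2-yl)-5-(triethylsilyloxy)cyclopent-1-en-1-yl]cyclopropane-1-carboxylate (trans-divinyl isomer of 10) | COC(=O)[C@@]1(C(=C)O[Si](C)(C)C(C)(C)C)C[C@H]1C1=C(C)CC[C@@]1(O[Si](CC)(CC)CC)C(C)C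
F3 | step 8 | methyl (1R,4R,5R,6R)-9-(tert-butyldimethylsilyloxy)-6-hydroxy-4-(triethylsilyloxy)dauc-8-en-14-oate (5β-H, 6β-OH) | COC(=O)C1=C(O[Si](C)(C)C(C)(C)C)C[C@@]2(C)CC[C@@](O[Si](CC)(CC)CC)(C(C)C)[C@H]2[C@H](O)C1
F4 | step 8 | methyl (1R,4R,5S)-9-(tert-butyldimethylsilyloxy)-6-oxo-4-(triethylsilyloxy)dauc-8-en-14-oate (cis-fused) | COC(=O)C1=C(O[Si](C)(C)C(C)(C)C)C[C@@]2(C)CC[C@@](O[Si](CC)(CC)CC)(C(C)C)[C@H]2C(=O)C1
F5 | step 8 | methyl (1R,4R,5R)-9-(tert-butyldimethylsilyloxy)-6-oxo-4-(triethylsilyloxy)dauc-8-en-14-oate (trans-fused) | COC(=O)C1=C(O[Si](C)(C)C(C)(C)C)C[C@@]2(C)CC[C@@](O[Si](CC)(CC)CC)(C(C)C)[C@@H]2C(=O)C1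
F6 | step 12 | (1R,4R,5S,6S,9R)-9-hydroxy-4-(triethylsilyloxy)dauc-8(14)-en-6-yl 4-(tert-butyldimethylsilyloxy)-3-methoxybenzoate | C=C1C[C@H](OC(=O)c2ccc(O[Si](C)(C)C(C)(C)C)c(OC)c2)[C@@H]2[C@](C)(CC[C@@]2(O[Si](CC)(CC)CC)C(C)C)C[C@H]1O
F7 | step 12 | (1R,4R,5S,6S,9S)-9-(chloroacetoxy)-4-(triethylsilyloxy)dauc-8(14)-en-6-yl 4-(tert-butyldimethylsilyloxy)-3-methoxybenzoate | C=C1C[C@H](OC(=O)c2ccc(O[Si](C)(C)C(C)(C)C)c(OC)c2)[C@@H]2[C@](C)(CC[C@@]2(O[Si](CC)(CC)CC)C(C)C)C[C@@H]1OC(=O)CCl
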